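**Retrosynthetic overview**
1. C50 skeleton = C20 + C10 + C20: two Wittig couplings of the end-group phosphonium salts 26 and 14 with 2,7-dimethylocta-2,4,6-trienedial 27; the side-chain CH2OH is carried as a methyl ester.
2. Both stereogenic end groups come from (R)-limonene 1: ring ozonolysis gives keto-acetal 4 (right end) or keto-aldehyde 16 (left end); limonene's C4 centre becomes C2' and C2.
3. Left end: prenyl by Wittig, hydration of the isopropenyl group, enone, then chain growth by a Saucy–Marbet propargyl Claisen [3,3] rearrangement (C7–C8 bond).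
4. Right end: geometrically pure (E)-dienone by alkyne carboalumination and Heck coupling, side chain by Wittig.
5. Ring order: the only ring (ε-ring) is closed in step 7 by a chair-like cation–olefin cyclisation in which C2' sets C6' (cis).

Assumptions: phosphonium salts 14 and 26 are crystallised as their E isomers and the final polyene is thermally equilibrated to all-E, as is usual for carotenoids. Carotenoid locants (C1–C15, C1'–C15') are used in the "Why" lines.

**Step 1**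
Reactants: 1 (R)-(+)-limonene
Product: 4 (5R)-7,7-dimethoxy-5-(prop-1-en-2-yl)heptan-2-one, via methoxy hydroperoxide aldehyde 2 (not isolated), via methoxy hydroperoxide acetal 3 (not isolated)
Conditions: O3 (1 eq), CH2Cl2/MeOH, −78 °C; TsOH (cat.), −78 °C → rt; NaHCO3, Me2S, rt
Reagents that add atoms: ozone O=[O+][O-]; methanol CO
Why: Selective ozonolysis of the more electron-rich ring alkene with in-situ acetalisation of the aldehyde terminus leaves the methyl ketone free; the limonene stereocentre is untouched.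

**Step 2**
Reactants: 4 (5R)-7,7-dimethoxy-5-(prop-1-en-2-yl)heptan-2-one
Product: 6 (5R)-7,7-dimethoxy-5-(prop-1-en-2-yl)hept-1-yne, via enol phosphate 5 (not isolated)
Conditions: LDA (1.1 eq), THF, −78 °C; ClP(O)(OEt)2; LDA (2.3 eq), −78 °C → rt
Reagents that add atoms: none
Why: Negishi one-pot conversion of a methyl ketone to a terminal alkyne by kinetic enol phosphate formation and β-elimination.

**Step 3**
Reactants: 6 (5R)-7,7-dimethoxy-5-(prop-1-en-2-yl)hept-1-yne
Product: 8 (1E,5R)-1-iodo-7,7-dimethoxy-2-methyl-5-(prop-1-en-2-yl)hept-1-ene, via alkenylalane 7 (not isolated)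
Conditions: Me3Al (3 eq), Cp2ZrCl2 (0.2 eq), H2O (1 eq), CH2Cl2, −30 °C; then I2, THF, −30 → 0 °C
Reagents that add atoms: trimethylaluminium C[Al](C)C; iodine II
Why: Zr-catalysed syn-carboalumination (Negishi, water-accelerated) followed by iodinolysis with retention gives the trisubstituted alkene as the pure E isomer, which later decides the C6' configuration.

**Step 4**
Reactants: 8 (1E,5R)-1-iodo-7,7-dimethoxy-2-methyl-5-(prop-1-en-2-yl)hept-1-ene
Product: 9 (3E,5E,9R)-11,11-dimethoxy-6-methyl-9-(prop-1-en-2-yl)undeca-3,5-dien-2-one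
Conditions: but-3-en-2-one (3 eq), Pd(OAc)2 (5 mol%), Bu4NCl, NaHCO3, DMF, 40 °C
Reagents that add atoms: but-3-en-2-one C=CC(C)=O
Why: Heck coupling under Jeffery conditions proceeds with retention of the vinyl iodide geometry and gives the (E,E)-dienone.

**Step 5**
Reactants: 9 (3E,5E,9R)-11,11-dimethoxy-6-methyl-9-(prop-1-en-2-yl)undeca-3,5-dien-2-one
Product: 10 (3R,6E,8E)-6-methyl-10-oxo-3-(prop-1-en-2-yl)undeca-6,8-dienal
Conditions: 1 M HCl, THF, rt
Reagents that add atoms: water O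
Why: Mild acetal hydrolysis frees the aldehyde; the stereocentre is β to it and not epimerisable.

**Step 6**
Reactants: 10 (3R,6E,8E)-6-methyl-10-oxo-3-(prop-1-en-2-yl)undeca-6,8-dienal
Product: 11 methyl (2E,5R,8E,10E)-2,8-dimethyl-12-oxo-5-(prop-1-en-2-yl)trideca-2,8,10-trienoate
Conditions: Ph3P=C(Me)CO2Me, CH2Cl2, rt
Reagents that add atoms: methyl 2-(triphenylphosphoranylidene)propanoate COC(=O)C(C)=P(c1ccccc1)(c1ccccc1)c1ccccc1
Why: The stabilised Wittig ylide reacts only with the aldehyde and gives the (E)-trisubstituted enoate of the C5 side chain.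

**Step 7**
Reactants: 11 methyl (2E,5R,8E,10E)-2,8-dimethyl-12-oxo-5-(prop-1-en-2-yl)trideca-2,8,10-trienoate
Product: 12 methyl (2E)-2-methyl-4-{(1R,5R)-4,6,6-trimethyl-5-[(1E)-3-oxobut-1-en-1-yl]cyclohex-3-en-1-yl}but-2-enoate
Conditions: 85% H3PO4, toluene, 30 °C
Reagents that add atoms: none
Why: Cation–olefin cyclisation (pseudoionone → α-ionone type): the tertiary cation from the isopropenyl group is attacked by the (E)-8,9-alkene through a chair with both chains equatorial, so the limonene-derived centre sets C6' cis (6'R), and kinetic loss of H-4' gives the ε double bond.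

**Step 8**
Reactants: 12 methyl (2E)-2-methyl-4-{(1R,5R)-4,6,6-trimethyl-5-[(1E)-3-oxobut-1-en-1-yl]cyclohex-3-en-1-yl}but-2-enoate
Product: 13 methyl (2E)-4-{(1R,5R)-5-[(1E)-3-hydroxy-3-methylpenta-1,4-dien-1-yl]-4,6,6-trimethylcyclohex-3-en-1-yl}-2-methylbut-2-enoate (carbinol epimers)
Conditions: CH2=CHMgBr (1.3 eq), THF, −40 → −10 °C; aq. NH4Cl
Reagents that add atoms: vinylmagnesium bromide C=C[Mg]Br
Why: Grignard 1,2-addition to the enone ketone is much faster than attack on the hindered conjugated ester; the new carbinol centre is lost in the next step.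

**Step 9**
Reactants: 13 methyl (2E)-4-{(1R,5R)-5-[(1E)-3-hydroxy-3-methylpenta-1,4-dien-1-yl]-4,6,6-trimethylcyclohex-3-en-1-yl}-2-methylbut-2-enoate
Product: 14 {(2E,4E)-5-[(1R,5R)-5-[(2E)-4-methoxy-3-methyl-4-oxobut-2-en-1-yl]-2,6,6-trimethylcyclohex-2-en-1-yl]-3-methylpenta-2,4-dien-1-yl}triphenylphosphonium bromide
Conditions: PPh3·HBr, MeOH, rt; crystallise (EtOAc)
Reagents that add atoms: triphenylphosphine hydrobromide Br.c1ccc(cc1)P(c1ccccc1)c1ccccc1
Why: Ionisation of the tertiary bis-allylic alcohol and capture of the pentadienyl cation by PPh3 at the primary terminus (SN1' allylic transposition, the standard C15-salt method) gives the conjugated salt, mainly 9'E.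

**Step 10**
Reactants: 1 (R)-(+)-limonene
Product: 16 (3R)-6-oxo-3-(prop-1-en-2-yl)heptanal, via limonene ring ozonide 15 (not isolated)
Conditions: O3 (1.0 eq, Sudan Red 7B end point), CH2Cl2, −78 °C; PPh3 (1.1 eq), −78 °C → rt
Reagents that add atoms: ozone O=[O+][O-]
Why: Ozonolysis with reductive work-up: in the non-participating solvent the carbonyl oxide from the more electron-rich ring alkene recloses on the tethered aldehyde to the secondary ozonide (Criegee mechanism), which PPh3 reduces to the keto-aldehyde with the stereocentre unchanged.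

**Step 11**
Reactants: 16 (3R)-6-oxo-3-(prop-1-en-2-yl)heptanal
Product: 17 (5R)-8-methyl-5-(prop-1-en-2-yl)non-7-en-2-one
Conditions: i-PrPPh3I, n-BuLi, THF, 0 °C; ylide (1.0 eq) added to 16, −78 → 0 °C
Reagents that add atoms: isopropylidenetriphenylphosphorane (made in the flask from isopropyltriphenylphosphonium iodide) CC(C)=P(c1ccccc1)(c1ccccc1)c1ccccc1
Why: Chemoselective Wittig olefination of the aldehyde over the methyl ketone at low temperature installs the prenyl group.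

**Step 12**
Reactants: 17 (5R)-8-methyl-5-(prop-1-en-2-yl)non-7-en-2-one
Product: 18 (5R)-5-(2-hydroxypropan-2-yl)-8-methylnon-7-en-2-one
Conditions: Co(acac)2 (20 mol%), PhSiH3, O2 (1 atm), THF, 0 °C → rt
Reagents that add atoms: dioxygen O=O
Why: Mukaiyama (HAT) Markovnikov hydration is faster at the 1,1-disubstituted isopropenyl alkene than at the trisubstituted prenyl alkene and tolerates the ketone.

**Step 13**
Reactants: 18 (5R)-5-(2-hydroxypropan-2-yl)-8-methylnon-7-en-2-one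
Product: 19 (3E,5S)-5-(2-hydroxypropan-2-yl)-8-methylnona-3,7-dien-2-one
Conditions: IBX (1.5 eq), toluene/DMSO (2:1), 65 °C
Reagents that add atoms: none
Why: IBX (Nicolaou) α,β-dehydrogenation can only occur on the CH2–CH2 side of the methyl ketone and gives the (E)-enone; the stereocentre keeps its geometry and only its CIP label changes.

**Step 14**
Reactants: 19 (3E,5S)-5-(2-hydroxypropan-2-yl)-8-methylnona-3,7-dien-2-one
Product: 20 (4E,6S)-6-(2-hydroxypropan-2-yl)-3,9-dimethyldeca-4,8-dien-1-yn-3-ol (C3 epimers)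
Conditions: HC≡CMgBr (2.5 eq), THF, 0 °C; aq. NH4Cl
Reagents that add atoms: ethynylmagnesium bromide C#C[Mg]Br
Why: Ethynyl Grignard 1,2-addition to the enone gives the tertiary propargylic alcohol needed for the Claisen step.

**Step 15**
Reactants: 20 (4E,6S)-6-(2-hydroxypropan-2-yl)-3,9-dimethyldeca-4,8-dien-1-yn-3-ol
Product: 24 (3E,5E,7E,9S)-9-{2-[(2-methoxypropan-2-yl)oxy]propan-2-yl}-6,12-dimethyltrideca-3,5,7,11-tetraen-2-one, via bis-MOP ketal 21 (not isolated), via propargyl isopropenyl ether 22 (not isolated), via allenyl ketone 23 (not isolated)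
Conditions: 2-methoxypropene (5 eq), TsOH (0.2 mol%), toluene, 95 °C (sealed); NaOMe (cat.), MeOH, 0 °C; I2 (cat.), hexane, rt
Reagents that add atoms: 2-methoxypropene COC(C)=C
Why: Saucy–Marbet propargyl Claisen [3,3]-sigmatropic rearrangement forms the C7–C8 bond; base moves the allene into conjugation, iodine equilibrates C5=C6 towards E (about 3:1), and the reagent also masks the tertiary OH as its MOP ether.

**Step 16**
Reactants: 24 (3E,5E,7E,9S)-9-{2-[(2-methoxypropan-2-yl)oxy]propan-2-yl}-6,12-dimethyltrideca-3,5,7,11-tetraen-2-one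
Product: 25 (4E,6E,8E,10S)-10-{2-[(2-methoxypropan-2-yl)oxy]propan-2-yl}-3,7,13-trimethyltetradeca-1,4,6,8,12-pentaen-3-ol (C3 epimers)
Conditions: CH2=CHMgBr (1.3 eq), THF, −20 °C; pH 7 phosphate buffer
Reagents that add atoms: vinylmagnesium bromide C=C[Mg]Br
Why: Grignard 1,2-addition to the polyenone, as in the industrial vinylpseudoionol synthesis; the neutral quench keeps the acid-labile MOP ether.

**Step 17**
Reactants: 25 (4E,6E,8E,10S)-10-{2-[(2-methoxypropan-2-yl)oxy]propan-2-yl}-3,7,13-trimethyltetradeca-1,4,6,8,12-pentaen-3-ol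
Product: 26 [(2E,4E,6E,8E,10S)-10-(2-hydroxypropan-2-yl)-3,7,13-trimethyltetradeca-2,4,6,8,12-pentaen-1-yl]triphenylphosphonium bromide
Conditions: PPh3·HBr, MeOH, rt; crystallise
Reagents that add atoms: triphenylphosphine hydrobromide Br.c1ccc(cc1)P(c1ccccc1)c1ccccc1
Why: SN1' phosphonium salt formation at the primary terminus of the polyenyl cation; acidic methanol also removes the MOP ether, and crystallisation removes the minor 5Z/9Z isomers.

**Step 18**
Reactants: 26 [(2E,4E,6E,8E,10S)-10-(2-hydroxypropan-2-yl)-3,7,13-trimethyltetradeca-2,4,6,8,12-pentaen-1-yl]triphenylphosphonium bromide; 27 (2E,4E,6E)-2,7-dimethylocta-2,4,6-trienedial (3 eq)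
Product: 29 (2E,4E,6E,8E,10E,12E,14E,16E,18S)-18-(2-hydroxypropan-2-yl)-2,7,11,15,21-pentamethyldocosa-2,4,6,8,10,12,14,16,20-nonaenal, via phosphorus ylide 28 (not isolated)
Conditions: NaOMe (1.05 eq), MeOH/CH2Cl2, 0 °C → rt
Reagents that add atoms: none
Why: Wittig mono-olefination of the symmetrical C10 dialdehyde used in excess (standard apo-carotenal synthesis); the C11=C12 Z isomer equilibrates to E on warming.

**Step 19**
Reactants: 29 (C30 hydroxy-aldehyde); 14 (right-hand C20 phosphonium bromide)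
Product: 31 C50 methyl ester of the target (side-chain CO2Me in place of CH2OH; 2S 2'R 6'R all-E), via phosphorus ylide 30 (not isolated)
Conditions: NaOMe (1.1 eq), MeOH/CH2Cl2, rt; then heptane, reflux; crystallise
Reagents that add atoms: none
Why: The second Wittig coupling completes the C50 chain; thermal Z→E isomerisation and crystallisation give the all-E polyene without touching the three sp3 stereocentres.

**Step 20**
Reactants: 31 (C50 methyl ester)
Product: 32 target CNP0409952.1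
Conditions: DIBAL-H (4 eq), CH2Cl2, −78 → −40 °C; Rochelle salt
Reagents that add atoms: none
Why: DIBAL 1,2-reduction of the conjugated ester gives the (E)-allylic alcohol; the polyene and the tertiary alcohol are inert.

**Compound list**
1 | (R)-(+)-limonene | CC1=CC[C@@H](CC1)C(C)=C | starting material
2 | (3R)-6-hydroperoxy-6-methoxy-3-(prop-1-en-2-yl)heptanal (C6 epimers) | O=CC[C@@H](CCC(C)(OC)OO)C(C)=C | intermediate (not isolated)
3 | (5R)-2-hydroperoxy-2,7,7-trimethoxy-5-(prop-1-en-2-yl)heptane | COC(OC)C[C@@H](CCC(C)(OC)OO)C(C)=C | intermediate (not isolated)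
4 | (5R)-7,7-dimethoxy-5-(prop-1-en-2-yl)heptan-2-one | COC(OC)C[C@@H](CCC(C)=O)C(C)=C | intermediate
5 | diethyl (5R)-7,7-dimethoxy-5-(prop-1-en-2-yl)hept-1-en-2-yl phosphate | COC(OC)C[C@@H](CCC(=C)OP(=O)(OCC)OCC)C(C)=C | intermediate (not isolated)
6 | (5R)-7,7-dimethoxy-5-(prop-1-en-2-yl)hept-1-yne | COC(OC)C[C@@H](CCC#C)C(C)=C | intermediate
7 | [(1E,5R)-7,7-dimethoxy-2-methyl-5-(prop-1-en-2-yl)hept-1-en-1-yl]dimethylalane | COC(OC)C[C@@H](CC/C(C)=C/[Al](C)C)C(C)=C | intermediate (not isolated)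
8 | (1E,5R)-1-iodo-7,7-dimethoxy-2-methyl-5-(prop-1-en-2-yl)hept-1-ene | COC(OC)C[C@@H](CC/C(C)=C/I)C(C)=C | intermediate
9 | (3E,5E,9R)-11,11-dimethoxy-6-methyl-9-(prop-1-en-2-yl)undeca-3,5-dien-2-one | COC(OC)C[C@@H](CC/C(C)=C/C=C/C(C)=O)C(C)=C | intermediate
10 | (3R,6E,8E)-6-methyl-10-oxo-3-(prop-1-en-2-yl)undeca-6,8-dienal | O=CC[C@@H](CC/C(C)=C/C=C/C(C)=O)C(C)=C | intermediate
11 | methyl (2E,5R,8E,10E)-2,8-dimethyl-12-oxo-5-(prop-1-en-2-yl)trideca-2,8,10-trienoate | COC(=O)/C(C)=C/C[C@@H](CC/C(C)=C/C=C/C(C)=O)C(C)=C | intermediate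
12 | methyl (2E)-2-methyl-4-{(1R,5R)-4,6,6-trimethyl-5-[(1E)-3-oxobut-1-en-1-yl]cyclohex-3-en-1-yl}but-2-enoate | CC(=O)/C=C/[C@@H]1C(C)=CC[C@H](C/C=C(\C)C(=O)OC)C1(C)C | intermediate
13 | methyl (2E)-4-{(1R,5R)-5-[(1E)-3-hydroxy-3-methylpenta-1,4-dien-1-yl]-4,6,6-trimethylcyclohex-3-en-1-yl}-2-methylbut-2-enoate (carbinol epimers) | C=CC(C)(O)/C=C/[C@@H]1C(C)=CC[C@H](C/C=C(\C)C(=O)OC)C1(C)C | intermediate
14 | {(2E,4E)-5-[(1R,5R)-5-[(2E)-4-methoxy-3-methyl-4-oxobut-2-en-1-yl]-2,6,6-trimethylcyclohex-2-en-1-yl]-3-methylpenta-2,4-dien-1-yl}triphenylphosphonium bromide | [Br-].c2ccccc2[P+](c2ccccc2)(c2ccccc2)C/C=C(C)/C=C/[C@@H]1C(C)=CC[C@H](C/C=C(\C)C(=O)OC)C1(C)C | intermediate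
15 | limonene secondary ozonide, (4R)-1-methyl-4-(prop-1-en-2-yl)-7,8,9-trioxabicyclo[4.2.1]nonane (bridgehead epimers) | CC12CC[C@@H](C(C)=C)CC(OO1)O2 | intermediate (not isolated)
16 | (3R)-6-oxo-3-(prop-1-en-2-yl)heptanal | O=CC[C@@H](CCC(C)=O)C(C)=C | intermediate
17 | (5R)-8-methyl-5-(prop-1-en-2-yl)non-7-en-2-one | CC(C)=CC[C@@H](CCC(C)=O)C(C)=C | intermediate
18 | (5R)-5-(2-hydroxypropan-2-yl)-8-methylnon-7-en-2-one | CC(C)=CC[C@@H](CCC(C)=O)C(C)(C)O | intermediate
19 | (3E,5S)-5-(2-hydroxypropan-2-yl)-8-methylnona-3,7-dien-2-one | CC(C)=CC[C@@H](/C=C/C(C)=O)C(C)(C)O | intermediate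
20 | (4E,6S)-6-(2-hydroxypropan-2-yl)-3,9-dimethyldeca-4,8-dien-1-yn-3-ol (C3 epimers) | CC(C)=CC[C@@H](/C=C/C(C)(O)C#C)C(C)(C)O | intermediate
21 | bis(2-methoxypropan-2-yl) ether of 20 | CC(C)=CC[C@@H](/C=C/C(C)(OC(C)(C)OC)C#C)C(C)(C)OC(C)(C)OC | intermediate (not isolated)
22 | propargyl isopropenyl ether of 20 with the tertiary OH as MOP ether | CC(C)=CC[C@@H](/C=C/C(C)(OC(C)=C)C#C)C(C)(C)OC(C)(C)OC | intermediate (not isolated)
23 | (7E,9S)-9-{2-[(2-methoxypropan-2-yl)oxy]propan-2-yl}-6,12-dimethyltrideca-4,5,7,11-tetraen-2-one | CC(C)=CC[C@@H](/C=C/C(C)=C=CCC(C)=O)C(C)(C)OC(C)(C)OC | intermediate (not isolated)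
24 | (3E,5E,7E,9S)-9-{2-[(2-methoxypropan-2-yl)oxy]propan-2-yl}-6,12-dimethyltrideca-3,5,7,11-tetraen-2-one | CC(C)=CC[C@@H](/C=C/C(C)=C/C=C/C(C)=O)C(C)(C)OC(C)(C)OC | intermediate
25 | (4E,6E,8E,10S)-10-{2-[(2-methoxypropan-2-yl)oxy]propan-2-yl}-3,7,13-trimethyltetradeca-1,4,6,8,12-pentaen-3-ol (C3 epimers) | CC(C)=CC[C@@H](/C=C/C(C)=C/C=C/C(C)(O)C=C)C(C)(C)OC(C)(C)OC | intermediate
26 | [(2E,4E,6E,8E,10S)-10-(2-hydroxypropan-2-yl)-3,7,13-trimethyltetradeca-2,4,6,8,12-pentaen-1-yl]triphenylphosphonium bromide | CC(C)=CC[C@@H](/C=C/C(C)=C/C=C/C(C)=C/C[P+](c1ccccc1)(c1ccccc1)c1ccccc1)C(C)(C)O.[Br-] | intermediate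
27 | (2E,4E,6E)-2,7-dimethylocta-2,4,6-trienedial | O=C/C(C)=C/C=C/C=C(C)/C=O | starting material
28 | ylide of 26 | CC(C)=CC[C@@H](/C=C/C(C)=C/C=C/C(C)=C/C=P(c1ccccc1)(c1ccccc1)c1ccccc1)C(C)(C)O | intermediate (not isolated)
29 | (2E,4E,6E,8E,10E,12E,14E,16E,18S)-18-(2-hydroxypropan-2-yl)-2,7,11,15,21-pentamethyldocosa-2,4,6,8,10,12,14,16,20-nonaenal | CC(C)=CC[C@@H](/C=C/C(C)=C/C=C/C(C)=C/C=C/C(C)=C/C=C/C=C(C)/C=O)C(C)(C)O | intermediate
30 | ylide of 14 | c2ccccc2P(c2ccccc2)(c2ccccc2)=C/C=C(C)/C=C/[C@@H]1C(C)=CC[C@H](C/C=C(\C)C(=O)OC)C1(C)C | intermediate (not isolated)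
31 | methyl ester of the target (side-chain CO2Me in place of CH2OH; 2S,2'R,6'R, all-E) | CC(C)=CC[C@@H](/C=C/C(C)=C/C=C/C(C)=C/C=C/C(C)=C/C=C/C=C(C)/C=C/C=C(C)/C=C/[C@@H]1C(C)=CC[C@H](C/C=C(\C)C(=O)OC)C1(C)C)C(C)(C)O | intermediate
32 | CNP0409952.1, (2S,2'R,6'R) all-E C50 carotenoid | CC(C)=CC[C@@H](/C=C/C(C)=C/C=C/C(C)=C/C=C/C(C)=C/C=C/C=C(C)/C=C/C=C(C)/C=C/[C@@H]1C(C)=CC[C@H](C/C=C(\C)CO)C1(C)C)C(C)(C)O | target

**Totals**
Total steps: 20. Longest linear sequence: 11 (steps 1–9, 19, 20; equally 10–17, 18–20).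

**Three steps most likely to fail**

Step 7 (ring closure). The free tertiary cation next to the C2' hydrogen can lose or shift that hydrogen before the deactivated dienone alkene attacks, eroding C2' and the cis selectivity, and α/β/γ alkene mixtures are possible. The fallback sets out from 11 and comes back at 12. Hg(OTf)2·N,N-dimethylaniline in MeNO2 at −20 °C (Nishizawa olefin cyclisation, a bridged mercurinium ion in place of a free cation), followed by brine, gives the ring-closed methyl (2E)-4-{(1R,5R)-6-[(chloromercurio)methyl]-4,6-dimethyl-5-[(1E)-3-oxobut-1-en-1-yl]cyclohex-3-en-1-yl}-2-methylbut-2-enoate F1. Alkaline NaBH4 turns CH2HgCl into the second methyl group and also reduces the ketone, giving methyl (2E)-4-{(1R,5R)-5-[(1E)-3-hydroxybut-1-en-1-yl]-4,6,6-trimethylcyclohex-3-en-1-yl}-2-methylbut-2-enoate F2. MnO2 in CH2Cl2 reoxidises the allylic alcohol to 12.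

Step 12 (hydration). The prenyl alkene may compete in the HAT hydration. The fallback sets out from 17 and comes back at 19. Oxymercuration with Hg(OAc)2 in THF/H2O, which strongly prefers the 1,1-disubstituted alkene, gives [(3R)-2-hydroxy-2-methyl-3-(3-methylbut-2-en-1-yl)-6-oxoheptyl]mercury acetate F3. NaBH4/NaOH removes mercury and reduces the ketone to (5R)-5-(2-hydroxypropan-2-yl)-8-methylnon-7-en-2-ol F4. IBX (3 eq, DMSO, 70 °C) then oxidises the secondary alcohol and dehydrogenates the ketone in one operation to 19.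

Step 15 (Saucy–Marbet). The rearrangement gives a C5=C6 E/Z mixture, the isopropenyl ether can also rearrange through the neighbouring C4=C5 alkene (allyl Claisen), and the hot acid may dehydrate the tertiary carbinols. The fallback sets out from 19 and comes back at 26, building the chain as C2 + C5 by Wittig chemistry. Vinylmagnesium bromide gives (4E,6S)-6-(2-hydroxypropan-2-yl)-3,9-dimethyldeca-1,4,8-trien-3-ol F5. PPh3·HBr in MeOH gives the crystalline [(2E,4E,6S)-6-(2-hydroxypropan-2-yl)-3,9-dimethyldeca-2,4,8-trien-1-yl]triphenylphosphonium bromide F6. NaOMe generates its ylide F7, which reacts with commercial (E)-4-acetoxy-2-methylbut-2-enal to give (2E,4E,6E,8E,10S)-10-(2-hydroxypropan-2-yl)-3,7,13-trimethyltetradeca-2,4,6,8,12-pentaen-1-yl acetate F8. K2CO3/MeOH gives the corresponding pentaenol F9, and PPh3·HBr converts it to 26.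

**Further compounds**
F1 | step 7 | methyl (2E)-4-{(1R,5R)-6-[(chloromercurio)methyl]-4,6-dimethyl-5-[(1E)-3-oxobut-1-en-1-yl]cyclohex-3-en-1-yl}-2-methylbut-2-enoate (C6 as formed) | CC(=O)/C=C/[C@@H]1C(C)=CC[C@H](C/C=C(\C)C(=O)OC)C1(C)C[Hg]Cl
F2 | step 7 | methyl (2E)-4-{(1R,5R)-5-[(1E)-3-hydroxybut-1-en-1-yl]-4,6,6-trimethylcyclohex-3-en-1-yl}-2-methylbut-2-enoate (carbinol epimers) | CC(O)/C=C/[C@@H]1C(C)=CC[C@H](C/C=C(\C)C(=O)OC)C1(C)C
F3 | step 12 | [(3R)-2-hydroxy-2-methyl-3-(3-methylbut-2-en-1-yl)-6-oxoheptyl]mercury acetate (C2 epimers) | CC(=O)O[Hg]CC(C)(O)[C@@H](CC=C(C)C)CCC(C)=O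
F4 | step 12 | (5R)-5-(2-hydroxypropan-2-yl)-8-methylnon-7-en-2-ol (C2 epimers) | CC(C)=CC[C@@H](CCC(C)O)C(C)(C)O
F5 | step 15 | (4E,6S)-6-(2-hydroxypropan-2-yl)-3,9-dimethyldeca-1,4,8-trien-3-ol (C3 epimers) | CC(C)=CC[C@@H](/C=C/C(C)(O)C=C)C(C)(C)O
F6 | step 15 | [(2E,4E,6S)-6-(2-hydroxypropan-2-yl)-3,9-dimethyldeca-2,4,8-trien-1-yl]triphenylphosphonium bromide | CC(C)=CC[C@@H](/C=C/C(C)=C/C[P+](c1ccccc1)(c1ccccc1)c1ccccc1)C(C)(C)O.[Br-]
F7 | step 15 | ylide of F6 | CC(C)=CC[C@@H](/C=C/C(C)=C/C=P(c1ccccc1)(c1ccccc1)c1ccccc1)C(C)(C)O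
F8 | step 15 | (2E,4E,6E,8E,10S)-10-(2-hydroxypropan-2-yl)-3,7,13-trimethyltetradeca-2,4,6,8,12-pentaen-1-yl acetate | CC(C)=CC[C@@H](/C=C/C(C)=C/C=C/C(C)=C/COC(C)=O)C(C)(C)O
F9 | step 15 | (2E,4E,6E,8E,10S)-10-(2-hydroxypropan-2-yl)-3,7,13-trimethyltetradeca-2,4,6,8,12-pentaen-1-ol | CC(C)=CC[C@@H](/C=C/C(C)=C/C=C/C(C)=C/CO)C(C)(C)O
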